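Assumption: compound numbers are assigned in the forward route, so the overview uses descriptions only. Compounds 1, 3 and 6 are taken as commercially available.

## Retrosynthetic overview
1. (−)-Carinol comes from global hydrogenolysis of a tri-O-benzyl diol. Its two CH2OH arms are unmasked from a CO2H (LiAlH4) and an (E)-propenyl group (O3/NaBH4).
2. The key disconnection is the central C2–C3 (lignan C8–C8') bond. A chelation-controlled Ireland–Claisen rearrangement of an α-benzyloxy-α-benzyl ester enolate onto a (Z)-allylic ester makes the tertiary carbinol and the adjacent methine in one C–C bond formation. This replaces the usual butyrolactone alkylation, α-hydroxylation and reduction sequence.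
3. Absolute configuration comes by 1,3-chirality transfer from one purchased stereocentre, (S)-but-3-yn-2-ol. The acid partner is used racemic because its stereocentre is erased on enolisation.
4. Both halves come from the same O-benzylvanillyl bromide, by C-benzylation of the butynol (then Lindlar reduction) and of the benzyloxyacetic acid dianion.
5. No rings are formed. The target is acyclic and both arenes are bought intact; the only six-membered array is the chair transition state of the [3,3] shift.

## Forward route

**Step 1**
Reactants: 1, 4-(benzyloxy)-3-methoxybenzyl alcohol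
Product: 2, 4-(benzyloxy)-3-methoxybenzyl bromide (used crude)
Conditions: PBr3 (0.4 equiv), Et2O, 0 °C, 1 h
Reagents that add atoms: phosphorus tribromide, BrP(Br)Br
Why: This is a PBr3 bromination (SN2 on the activated phosphite ester) of an electron-rich benzylic alcohol, in which the aryl ethers are inert at 0 °C and no stereocentre is involved.

**Step 2**
Reactants: 3, (S)-but-3-yn-2-ol; 2, benzyl bromide
Product: 4, (S)-5-[4-(benzyloxy)-3-methoxyphenyl]pent-3-yn-2-ol
Conditions: 3, EtMgBr (2.1 equiv), THF, 0 °C → rt; CuBr·SMe2 (10 mol %), then 2, 0 → 45 °C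
Reagents that add atoms: none (all heavy atoms come from 2 and 3)
Why: This is a Cu(I)-catalysed sp–sp3 coupling of the alkynylmagnesium O,C-dianion with a very reactive benzylic bromide, in which the Mg alkoxide is a poor nucleophile so C-alkylation wins, the medium does not promote alkyne-to-allene isomerisation, and the (S)-carbinol centre is untouched.

**Step 3**
Reactants: 4
Product: 5, (2S,3Z)-5-[4-(benzyloxy)-3-methoxyphenyl]pent-3-en-2-ol
Conditions: H2 (1 atm), Lindlar catalyst, quinoline, EtOAc, rt, stopped at 1 equiv H2
Reagents that add atoms: none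
Why: Lindlar semihydrogenation delivers H2 syn on poisoned Pd to give the Z-alkene needed for the relative configuration, and the aryl benzyl ether and carbinol centre survive.

**Step 4**
Reactants: 6, benzyloxyacetic acid; 2, benzyl bromide
Product: 7, (±)-2-(benzyloxy)-3-[4-(benzyloxy)-3-methoxyphenyl]propanoic acid
Conditions: LDA (2.2 equiv), THF/DMPU, −78 → −30 °C; then 2, −78 °C → rt; acid/base extraction
Reagents that add atoms: none
Why: This is a carboxylic acid dianion (enediolate) alkylation with a reactive benzylic halide, and the new stereocentre is deliberately racemic because it is planarised in Step 6.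

**Step 5**
Reactants: 5, (S,Z)-allylic alcohol; 7, racemic acid
Product: 8, (2S,3Z)-5-[4-(benzyloxy)-3-methoxyphenyl]pent-3-en-2-yl (2RS)-2-(benzyloxy)-3-[4-(benzyloxy)-3-methoxyphenyl]propanoate (about 1:1 epimers at the acyl α-carbon)
Conditions: EDC·HCl, DMAP, CH2Cl2, 0 °C → rt
Reagents that add atoms: none
Why: Steglich esterification forms the acyl–O bond, so the allylic C–O stereocentre and the Z-alkene are retained, and the epimer mixture does not matter.

**Step 6 (key step)**
Reactants: 8
Product: 9, (2S,3S,4E)-2-(benzyloxy)-2,3-bis[4-(benzyloxy)-3-methoxybenzyl]hex-4-enoic acid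
Conditions: LDA (1.3 equiv), THF, −78 °C, 1 h; TMSCl/Et3N, −78 °C → rt, then 55 °C, 6 h; 1 M HCl work-up
Reagents that add atoms: none (TMS is lost on work-up)
Why: In this Ireland–Claisen rearrangement, both epimers of 8 converge on the Li-chelated enolate (OBn cis to OLi, ArCH2 cis to O-allyl), and its silyl ketene acetal reacts through a chair with the carbinol methyl equatorial (the axial alternative clashes 1,3-diaxially with the Z-substituent), so the C–C bond forms suprafacially on the face vacated by the (S)-C–O bond; the Z-olefin/chelated-enolate pairing gives the OBn/C3-benzyl anti relationship and sets both (2S) and (3S) at once (expected dr about 8–10:1, with the minor isomer removed here or at 10).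

**Step 7**
Reactants: 9
Product: 10, (2S,3S,4E)-2-(benzyloxy)-2,3-bis[4-(benzyloxy)-3-methoxybenzyl]hex-4-en-1-ol
Conditions: LiAlH4 (3 equiv), THF, 0 °C → reflux; Fieser work-up
Reagents that add atoms: none
Why: LiAlH4 reduces the hindered, non-epimerisable α-quaternary acid to the primary alcohol, while the isolated alkene and the benzyl ethers are inert.

**Step 8**
Reactants: 10
Product: 11, (2S,3S)-2-(benzyloxy)-2,3-bis[4-(benzyloxy)-3-methoxybenzyl]butane-1,4-diol
Conditions: O3, CH2Cl2/MeOH (Sudan Red 7B end-point indicator), −78 °C; then NaBH4, −78 °C → rt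
Reagents that add atoms: ozone, [O-][O+]=O
Why: Ozonolysis (Criegee cleavage) with reductive work-up takes the 1,2-disubstituted alkene much faster than the dialkoxyarenes when dosed to the indicator end-point, C5–C6 leave as acetaldehyde/ethanol, and immediate borohydride reduction of the aldehyde/lactol prevents epimerisation at C3.

**Step 9**
Reactants: 11
Product: 12, (−)-carinol, (2S,3S)-2,3-bis(4-hydroxy-3-methoxybenzyl)butane-1,2,4-triol
Conditions: H2 (3 atm), 20% Pd(OH)2/C, EtOH/EtOAc, rt
Reagents that add atoms: none
Why: Catalytic hydrogenolysis cleaves all three PhCH2–O bonds (two aryl ethers and the tertiary alkyl ether) on the benzyl side, so C2 is untouched, and the skeleton has only ArCH2–C bonds, which cannot be hydrogenolysed.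

## Compound list
1 | 4-(benzyloxy)-3-methoxybenzyl alcohol | COc1cc(CO)ccc1OCc1ccccc1 | starting material
2 | 4-(benzyloxy)-3-methoxybenzyl bromide | COc1cc(CBr)ccc1OCc1ccccc1 | intermediate
3 | (S)-but-3-yn-2-ol | C[C@H](O)C#C | starting material
4 | (S)-5-[4-(benzyloxy)-3-methoxyphenyl]pent-3-yn-2-ol | C[C@H](O)C#CCc1ccc(OCc2ccccc2)c(OC)c1 | intermediate
5 | (2S,3Z)-5-[4-(benzyloxy)-3-methoxyphenyl]pent-3-en-2-ol | C[C@H](O)/C=C\Cc1ccc(OCc2ccccc2)c(OC)c1 | intermediate
6 | benzyloxyacetic acid | OC(=O)COCc1ccccc1 | starting material
7 | (±)-2-(benzyloxy)-3-[4-(benzyloxy)-3-methoxyphenyl]propanoic acid | COc1cc(CC(OCc2ccccc2)C(=O)O)ccc1OCc1ccccc1 | intermediate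
8 | (2S,3Z)-5-arylpent-3-en-2-yl (2RS)-2-(benzyloxy)-3-arylpropanoate (aryl = 4-benzyloxy-3-methoxyphenyl) | C[C@H](OC(=O)C(OCc1ccccc1)Cc1ccc(OCc2ccccc2)c(OC)c1)/C=C\Cc1ccc(OCc2ccccc2)c(OC)c1 | intermediate
9 | (2S,3S,4E)-2-(benzyloxy)-2,3-bis[4-(benzyloxy)-3-methoxybenzyl]hex-4-enoic acid | COc1cc(C[C@@H](/C=C/C)[C@](OCc2ccccc2)(C(=O)O)Cc2ccc(OCc3ccccc3)c(OC)c2)ccc1OCc1ccccc1 | intermediate
10 | (2S,3S,4E)-2-(benzyloxy)-2,3-bis[4-(benzyloxy)-3-methoxybenzyl]hex-4-en-1-ol | COc1cc(C[C@@H](/C=C/C)[C@](OCc2ccccc2)(CO)Cc2ccc(OCc3ccccc3)c(OC)c2)ccc1OCc1ccccc1 | intermediate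
11 | (2S,3S)-2-(benzyloxy)-2,3-bis[4-(benzyloxy)-3-methoxybenzyl]butane-1,4-diol | COc1cc(C[C@@H](CO)[C@](OCc2ccccc2)(CO)Cc2ccc(OCc3ccccc3)c(OC)c2)ccc1OCc1ccccc1 | intermediate
12 | (−)-carinol, (2S,3S)-2,3-bis(4-hydroxy-3-methoxybenzyl)butane-1,2,4-triol | COc1cc(C[C@@H](CO)[C@](O)(CO)Cc2ccc(O)c(OC)c2)ccc1O | target

## Summary
Total step count: 9.
Longest linear sequence: 8 steps (1 → 2 → 4 → 5 → 8 → 9 → 10 → 11 → 12, i.e. Steps 1, 2, 3, 5, 6, 7, 8, 9).

Steps most likely to fail:

1. **Step 6, Ireland–Claisen.** The risks are incomplete enolate-geometry control, chair/boat leakage, and a sluggish tetrasubstituted ketene acetal.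
   - Fallback: decouple the two centres. Rearrange the simple acetate of 5, which sets C3 alone by the same chirality transfer.
   - Condense the derived ester with O-benzylvanillin to the (E)-α-benzylidene ester and reduce it with DIBAL to the allylic alcohol.
   - Set C2 by reagent-controlled Sharpless asymmetric epoxidation, then hydrogenolyse the benzylic epoxide C–O bond in the final Pd/H2 step.

2. **Step 2, alkynyl–benzyl coupling.** The risks are Wurtz homocoupling of the electron-rich bromide and allene formation.
   - Fallback: drop the alkyne and form the Z-alkene directly.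
   - Use a salt-free Wittig reaction of the ylide from [2-(4-benzyloxy-3-methoxyphenyl)ethyl]triphenylphosphonium bromide with (S)-2-(TBSO)propanal (from ethyl (S)-lactate), then TBAF, to give 5.

3. **Step 4, dianion alkylation.** The risks are poor solubility and Wittig-type rearrangement of the benzyloxy enediolate.
   - Fallback: skip acid 7 entirely. Acylate 5 with benzyloxyacetyl chloride.
   - C-benzylate the resulting allyl glycolate lithium enolate with 2 at −78 °C, which is below the [3,3] threshold, to reach 8 by a linear ester-enolate route.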